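**Retrosynthetic overview**

- The strategy rests on ring A of the chroman-4-one. It carries oxygen on C7 and C8a and the acyl carbon C4 on C4a, which is the pattern of a 6-acyl-3-alkoxycyclohex-2-enone. Ring A is therefore carried as a cyclohexenone made from cyclohexane-1,3-dione and is aromatised (C5–C6) only after ring C exists.
- Ring C is disconnected at C2–C3 (enantioselective vinylogous Mukaiyama aldol of a bis(silyl) dienol ether with the chroman-6-carbaldehyde) and at O1–C8a (acid cyclodehydration of the δ-hydroxy β-diketone).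
- The chroman aldehyde comes from 2-(benzyloxy)phenol by para-bromination, propargyl ether Claisen rearrangement to the 2,2-dimethylchromene, salen-manganese epoxidation (sets the chroman C3), hydride opening at C4, silylation and formylation.
- Ring order: dihydropyran ring of the chroman first, pyranone ring C second, aromatic ring A last; desilylation and hydrogenolysis finish the route.

Key step: step 12

Assumption 1: the sense of induction of the two chiral catalysts is taken from the closest analogues (2,2-dimethylchromenes and indene for the (S,S)-salen manganese chloride; titanium/BINOL additions to aryl aldehydes for (S)-BINOL). If a first run showed the opposite sense, the mirror-image ligand would be used and nothing else would change.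

Assumption 2: monosilylation of the β-diketone is taken to fall on the ring oxygen; the isomer silylated on the acetyl oxygen would be expected to reach the same diene by loss of a methyl proton in the following step.

**Route**

Step 1
Reactants: 1 cyclohexane-1,3-dione; 2 benzyl alcohol
Product: 3 3-(benzyloxy)cyclohex-2-en-1-one
Conditions: p-TsOH·H2O (cat.), toluene, reflux, Dean–Stark
Reagents that add atoms: none
Why: Acid-catalysed O-alkylation of the dione enol (vinylogous Fischer esterification) with azeotropic removal of water should give the vinylogous benzyl ester as the thermodynamic product.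

Step 2
Reactants: 3 3-(benzyloxy)cyclohex-2-en-1-one
Product: 5 6-acetyl-3-(benzyloxy)cyclohex-2-en-1-one, via lithium dienolate 4 (not isolated)
Conditions: LiN(iPr)2 (2.1 equiv), THF, −78 °C; 1-acetylbenzotriazole (1.0 equiv), −78 → −20 °C; aq. NH4Cl
Reagents that add atoms: 1-acetylbenzotriazole, CC(=O)n1nnc2ccccc21
Why: Kinetic deprotonation of the vinylogous ester occurs at C6 (Stork–Danheiser regiochemistry) and the cross-conjugated lithium enolate should undergo Claisen-type C-acylation with the N-acylbenzotriazole, the second equivalent of base holding the more acidic β-diketone as its enolate so that proton transfer and a second acylation are suppressed.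

Step 3
Reactants: 5 6-acetyl-3-(benzyloxy)cyclohex-2-en-1-one
Product: 6 1-[4-(benzyloxy)-2-(trimethylsilyloxy)cyclohexa-1,3-dien-1-yl]ethan-1-one
Conditions: Me3SiCl (1.2 equiv), Et3N (1.5 equiv), Et2O, rt; filtration and concentration under argon
Reagents that add atoms: chlorotrimethylsilane, C[Si](C)(C)Cl
Why: O-silylation of the β-diketone enol (amine/chlorosilane) should fall on the ring oxygen, which is the more electron-rich oxygen of the vinylogous ester and belongs to the endocyclic enol favoured in 2-acylcyclohexanones, leaving the acetyl group as a methyl ketone.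

Step 4
Reactants: 6 1-[4-(benzyloxy)-2-(trimethylsilyloxy)cyclohexa-1,3-dien-1-yl]ethan-1-one
Product: 8 4-(benzyloxy)-2-(trimethylsilyloxy)-1-[1-(trimethylsilyloxy)ethenyl]cyclohexa-1,3-diene, via lithium enolate 7 (not isolated)
Conditions: LiN(iPr)2 (1.1 equiv), THF, −78 °C; Me3SiCl (1.3 equiv), −78 → 0 °C; pentane, filtration, used crude
Reagents that add atoms: chlorotrimethylsilane, C[Si](C)(C)Cl
Why: Kinetic enolisation of the methyl ketone (CH3 is its only α position, the ring CH2 next to the benzyloxy carbon being a slower vinylogous site) and O-silylation should give the 1,3-bis(silyloxy)diene in the way Chan-type dienes are prepared.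

Step 5
Reactants: 9 2-(benzyloxy)phenol
Product: 10 2-(benzyloxy)-4-bromophenol
Conditions: NBS (1.0 equiv), MeCN, −20 → 0 °C
Reagents that add atoms: N-bromosuccinimide, O=C1CCC(=O)N1Br
Why: Electrophilic aromatic bromination should go para to the free hydroxyl, the stronger director, at the least hindered activated position.

Step 6
Reactants: 10 2-(benzyloxy)-4-bromophenol; 11 3-chloro-3-methylbut-1-yne
Product: 12 2-(benzyloxy)-4-bromo-1-[(2-methylbut-3-yn-2-yl)oxy]benzene
Conditions: DBU (1.3 equiv), CuCl2·2H2O (cat.), MeCN, 0 °C → rt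
Reagents that add atoms: none
Why: Copper-catalysed propargylic substitution through a copper acetylide/propargyl cation pair lets the phenoxide take the tertiary carbon, where direct SN2 displacement is not possible.

Step 7
Reactants: 12 2-(benzyloxy)-4-bromo-1-[(2-methylbut-3-yn-2-yl)oxy]benzene
Product: 14 8-(benzyloxy)-6-bromo-2,2-dimethyl-2H-chromene, via allenylphenol 13 (not isolated)
Conditions: N,N-diethylaniline, 190 °C
Reagents that add atoms: none
Why: Aryl propargyl ether Claisen rearrangement to the only free ortho carbon, tautomerisation to the allenylphenol, 1,5-hydrogen shift to the ortho-quinone methide and oxa-6π electrocyclisation should give the chromene.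

Step 8
Reactants: 14 8-(benzyloxy)-6-bromo-2,2-dimethyl-2H-chromene
Product: 15 (3S,4S)-8-(benzyloxy)-6-bromo-3,4-epoxy-2,2-dimethylchromane
Conditions: (S,S)-[N,N'-bis(3,5-di-tert-butylsalicylidene)cyclohexane-1,2-diaminato]MnCl (4 mol%), 4-phenylpyridine N-oxide, NaOCl (aq., pH 11.3), CH2Cl2, 0 °C
Reagents that add atoms: sodium hypochlorite, [Na+].[O-]Cl
Why: Jacobsen–Katsuki epoxidation, for which the cis aryl-conjugated alkene of a 2,2-dimethylchromene is a favourable substrate; the (S,S)-diamine backbone of the trivalent manganese salen complex directs the side-on approach of the alkene to the oxo species so that C3 and C4 are both expected to be S.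

Step 9
Reactants: 15 (3S,4S)-8-(benzyloxy)-6-bromo-3,4-epoxy-2,2-dimethylchromane
Product: 16 (3S)-8-(benzyloxy)-6-bromo-2,2-dimethylchroman-3-ol
Conditions: LiAlH4 (1.0 equiv), THF, 0 °C; H2O, aq. NaOH work-up
Reagents that add atoms: none
Why: SN2 hydride opening of the epoxide at the benzylic C4, C3 being shielded by the quaternary C2; the C3–O bond is not touched, so C3 stays S, and the aryl bromide and benzyl ether should not react at 0 °C.

Step 10
Reactants: 16 (3S)-8-(benzyloxy)-6-bromo-2,2-dimethylchroman-3-ol
Product: 17 tert-butyl{[(3S)-8-(benzyloxy)-6-bromo-2,2-dimethylchroman-3-yl]oxy}dimethylsilane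
Conditions: TBSOTf (1.3 equiv), 2,6-lutidine (2 equiv), CH2Cl2, 0 °C
Reagents that add atoms: tert-butyldimethylsilyl trifluoromethanesulfonate, CC(C)(C)[Si](C)(C)OS(=O)(=O)C(F)(F)F
Why: Silyl triflate silylation of the hindered secondary alcohol protects it for the organolithium and titanium steps.

Step 11
Reactants: 17 tert-butyl{[(3S)-8-(benzyloxy)-6-bromo-2,2-dimethylchroman-3-yl]oxy}dimethylsilane
Product: 19 (3S)-8-(benzyloxy)-3-(tert-butyldimethylsilyloxy)-2,2-dimethylchroman-6-carbaldehyde, via aryllithium 18 (not isolated)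
Conditions: n-BuLi (1.1 equiv), THF, −78 °C; DMF (3 equiv), −78 → 0 °C; aq. NH4Cl
Reagents that add atoms: N,N-dimethylformamide, CN(C)C=O
Why: Bromine–lithium exchange at −78 °C is faster than any attack on the ethers, and Bouveault formylation of the aryllithium with DMF gives the aldehyde.

Step 12
Reactants: 19 (3S)-8-(benzyloxy)-3-(tert-butyldimethylsilyloxy)-2,2-dimethylchroman-6-carbaldehyde; 8 4-(benzyloxy)-2-(trimethylsilyloxy)-1-[1-(trimethylsilyloxy)ethenyl]cyclohexa-1,3-diene
Product: 22 (2S)-7-(benzyloxy)-2-[(3S)-8-(benzyloxy)-3-(tert-butyldimethylsilyloxy)-2,2-dimethylchroman-6-yl]-2,3,5,6-tetrahydro-4H-chromen-4-one, via silylated aldol adduct 20 (not isolated), via hydroxy diketone 21 (not isolated)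
Conditions: Ti(OiPr)4 (10 mol%), (S)-BINOL (10 mol%), 4 Å MS, THF, −78 °C → rt; then CF3CO2H, CH2Cl2, −20 → 0 °C; aq. NaHCO3
Reagents that add atoms: none
Why: The BINOLate of tetravalent titanium binds the aldehyde and the diene attacks through its terminal CH2 in an open transition state (vinylogous Mukaiyama aldol with silyl transfer, giving 20), which forms C2–C3; trifluoroacetic acid then removes the trimethylsilyl groups to give 21 and closes ring C. The closest known reaction type is the Ti(OiPr)4/BINOL-catalysed aldol addition of 1,3-bis(trimethylsilyloxy)-1,3-dienes to aryl aldehydes followed by acid cyclodehydration to 2-aryl-2,3-dihydro-4H-pyran-4-ones. Ring C closes by 6-exo-trig addition of the C2 hydroxyl to the ring carbonyl that becomes C8a, followed by loss of water to the C4a=C8a enol ether, so O1 is the former aldehyde oxygen and no bond at C2 is broken. C2 is set in the carbon–carbon bond formation by the (S)-BINOL ligand, which is expected to expose the aldehyde face leading to the (S)-carbinol, the remote chroman stereocentre having no influence. The step needs attack at the terminal carbon, a single mode of closure and retention at the electron-rich benzylic carbinol: the terminal CH2 is the only unhindered nucleophilic terminus, only the C8a carbonyl lies 1,5 to the new hydroxyl, and the acid is used cold, anhydrous and briefly so that the C2–O bond does not ionise and the benzyl enol ether and silyl ether survive.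

Step 13
Reactants: 22 (2S)-7-(benzyloxy)-2-[(3S)-8-(benzyloxy)-3-(tert-butyldimethylsilyloxy)-2,2-dimethylchroman-6-yl]-2,3,5,6-tetrahydro-4H-chromen-4-one
Product: 23 (2S)-7-(benzyloxy)-2-[(3S)-8-(benzyloxy)-3-(tert-butyldimethylsilyloxy)-2,2-dimethylchroman-6-yl]chroman-4-one
Conditions: DDQ (1.1 equiv), 1,4-dioxane, rt
Reagents that add atoms: none
Why: Quinone dehydrogenation, in which hydride abstraction from C5 gives a cation stabilised by O1 and the C7 benzyloxy group and loss of the C6 proton aromatises ring A; this should be much faster at room temperature than C2–C3 dehydrogenation or benzylic oxidation.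

Step 14
Reactants: 23 (2S)-7-(benzyloxy)-2-[(3S)-8-(benzyloxy)-3-(tert-butyldimethylsilyloxy)-2,2-dimethylchroman-6-yl]chroman-4-one
Product: 24 (2S)-7-(benzyloxy)-2-[(3S)-8-(benzyloxy)-3-hydroxy-2,2-dimethylchroman-6-yl]chroman-4-one
Conditions: HF·pyridine, pyridine, THF, 0 °C → rt
Reagents that add atoms: none
Why: Fluoride cleavage of the silyl ether under buffered, slightly acidic conditions, chosen because basic fluoride could open ring C by retro-oxa-Michael reaction and scramble C2.

Step 15
Reactants: 24 (2S)-7-(benzyloxy)-2-[(3S)-8-(benzyloxy)-3-hydroxy-2,2-dimethylchroman-6-yl]chroman-4-one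
Product: 25 (2S)-2-[(3S)-3,8-dihydroxy-2,2-dimethylchroman-6-yl]-7-hydroxychroman-4-one
Conditions: H2 (1 atm), 10% Pd/C, EtOAc, rt; stopped after two equivalents of H2
Reagents that add atoms: none
Why: Hydrogenolysis of the two aryl benzyl ethers over Pd/C under neutral conditions should be much faster than cleavage of the benzylic C2–O1 bond of ring C or reduction of the C4 ketone.

**Compound list**

1 | cyclohexane-1,3-dione | O=C1CCCC(=O)C1 | starting material
2 | benzyl alcohol | OCc1ccccc1 | starting material
3 | 3-(benzyloxy)cyclohex-2-en-1-one | O=C1CCCC(OCc2ccccc2)=C1 | intermediate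
4 | lithium 5-(benzyloxy)cyclohexa-1,5-dien-1-olate (forms in the flask) | [Li]OC1=CCCC(OCc2ccccc2)=C1 | intermediate
5 | 6-acetyl-3-(benzyloxy)cyclohex-2-en-1-one | CC(=O)C1CCC(OCc2ccccc2)=CC1=O | intermediate
6 | 1-[4-(benzyloxy)-2-(trimethylsilyloxy)cyclohexa-1,3-dien-1-yl]ethan-1-one | CC(=O)C1=C(O[Si](C)(C)C)C=C(OCc2ccccc2)CC1 | intermediate
7 | lithium 1-[4-(benzyloxy)-2-(trimethylsilyloxy)cyclohexa-1,3-dien-1-yl]ethen-1-olate (forms in the flask) | [Li]OC(=C)C1=C(O[Si](C)(C)C)C=C(OCc2ccccc2)CC1 | intermediate
8 | 4-(benzyloxy)-2-(trimethylsilyloxy)-1-[1-(trimethylsilyloxy)ethenyl]cyclohexa-1,3-diene | C=C(O[Si](C)(C)C)C1=C(O[Si](C)(C)C)C=C(OCc2ccccc2)CC1 | intermediate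
9 | 2-(benzyloxy)phenol | Oc1ccccc1OCc1ccccc1 | starting material
10 | 2-(benzyloxy)-4-bromophenol | Oc1ccc(Br)cc1OCc1ccccc1 | intermediate
11 | 3-chloro-3-methylbut-1-yne | CC(C)(Cl)C#C | starting material
12 | 2-(benzyloxy)-4-bromo-1-[(2-methylbut-3-yn-2-yl)oxy]benzene | C#CC(C)(C)Oc1ccc(Br)cc1OCc1ccccc1 | intermediate
13 | 2-(benzyloxy)-4-bromo-6-(3-methylbuta-1,2-dien-1-yl)phenol (forms in the flask) | CC(C)=C=Cc1cc(Br)cc(OCc2ccccc2)c1O | intermediate
14 | 8-(benzyloxy)-6-bromo-2,2-dimethyl-2H-chromene | CC1(C)C=Cc2cc(Br)cc(OCc3ccccc3)c2O1 | intermediate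
15 | (3S,4S)-8-(benzyloxy)-6-bromo-3,4-epoxy-2,2-dimethylchromane | CC1(C)Oc2c(OCc3ccccc3)cc(Br)cc2[C@@H]2O[C@@H]21 | intermediate
16 | (3S)-8-(benzyloxy)-6-bromo-2,2-dimethylchroman-3-ol | CC1(C)Oc2c(OCc3ccccc3)cc(Br)cc2C[C@@H]1O | intermediate
17 | tert-butyl{[(3S)-8-(benzyloxy)-6-bromo-2,2-dimethylchroman-3-yl]oxy}dimethylsilane | CC1(C)Oc2c(OCc3ccccc3)cc(Br)cc2C[C@@H]1O[Si](C)(C)C(C)(C)C | intermediate
18 | [(3S)-8-(benzyloxy)-3-(tert-butyldimethylsilyloxy)-2,2-dimethylchroman-6-yl]lithium (forms in the flask) | CC1(C)Oc2c(OCc3ccccc3)cc([Li])cc2C[C@@H]1O[Si](C)(C)C(C)(C)C | intermediate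
19 | (3S)-8-(benzyloxy)-3-(tert-butyldimethylsilyloxy)-2,2-dimethylchroman-6-carbaldehyde | CC1(C)Oc2c(OCc3ccccc3)cc(C=O)cc2C[C@@H]1O[Si](C)(C)C(C)(C)C | intermediate
20 | (3S)-1-[4-(benzyloxy)-2-(trimethylsilyloxy)cyclohexa-1,3-dien-1-yl]-3-[(3S)-8-(benzyloxy)-3-(tert-butyldimethylsilyloxy)-2,2-dimethylchroman-6-yl]-3-(trimethylsilyloxy)propan-1-one (forms in the flask) | CC1(C)Oc2c(OCc3ccccc3)cc([C@@H](O[Si](C)(C)C)CC(=O)C4=C(O[Si](C)(C)C)C=C(OCc5ccccc5)CC4)cc2C[C@@H]1O[Si](C)(C)C(C)(C)C | intermediate
21 | (3S)-1-[4-(benzyloxy)-2-hydroxycyclohexa-1,3-dien-1-yl]-3-[(3S)-8-(benzyloxy)-3-(tert-butyldimethylsilyloxy)-2,2-dimethylchroman-6-yl]-3-hydroxypropan-1-one (enol form of the δ-hydroxy β-diketone; forms in the flask) | CC1(C)Oc2c(OCc3ccccc3)cc([C@@H](O)CC(=O)C4=C(O)C=C(OCc5ccccc5)CC4)cc2C[C@@H]1O[Si](C)(C)C(C)(C)C | intermediate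
22 | (2S)-7-(benzyloxy)-2-[(3S)-8-(benzyloxy)-3-(tert-butyldimethylsilyloxy)-2,2-dimethylchroman-6-yl]-2,3,5,6-tetrahydro-4H-chromen-4-one | CC1(C)Oc2c(OCc3ccccc3)cc([C@@H]4CC(=O)C5=C(O4)C=C(OCc6ccccc6)CC5)cc2C[C@@H]1O[Si](C)(C)C(C)(C)C | intermediate
23 | (2S)-7-(benzyloxy)-2-[(3S)-8-(benzyloxy)-3-(tert-butyldimethylsilyloxy)-2,2-dimethylchroman-6-yl]chroman-4-one | CC1(C)Oc2c(OCc3ccccc3)cc([C@@H]4CC(=O)c5ccc(OCc6ccccc6)cc5O4)cc2C[C@@H]1O[Si](C)(C)C(C)(C)C | intermediate
24 | (2S)-7-(benzyloxy)-2-[(3S)-8-(benzyloxy)-3-hydroxy-2,2-dimethylchroman-6-yl]chroman-4-one | CC1(C)Oc2c(OCc3ccccc3)cc([C@@H]4CC(=O)c5ccc(OCc6ccccc6)cc5O4)cc2C[C@@H]1O | intermediate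
25 | (2S)-2-[(3S)-3,8-dihydroxy-2,2-dimethylchroman-6-yl]-7-hydroxychroman-4-one | CC1(C)Oc2c(O)cc([C@@H]3CC(=O)c4ccc(O)cc4O3)cc2C[C@@H]1O | target

**Step count and risks**

Total step count: 15. Longest linear sequence: 11 steps (steps 5–15, from 2-(benzyloxy)phenol 9).

Steps most likely to fail:

1. Step 12. Enantioface selection at the aldehyde may be poor, because the diene is fully substituted at its internal double bond and an uncatalysed silyl-transfer pathway can compete. In addition, ionisation of the p-alkoxybenzylic C–O bond during the acid closure may erode C2.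
   Fallback: catalyst control is replaced by separation with recycling. Setting out from 19 and 8, a BF3·OEt2-mediated Mukaiyama aldol (CH2Cl2, −78 °C, aqueous work-up) would give 21 together with its carbinol epimer, (3R)-1-[4-(benzyloxy)-2-hydroxycyclohexa-1,3-dien-1-yl]-3-[(3S)-8-(benzyloxy)-3-(tert-butyldimethylsilyloxy)-2,2-dimethylchroman-6-yl]-3-hydroxypropan-1-one F1. The same trifluoroacetic acid closure would then give 22 mixed with its C2 epimer, (2R)-7-(benzyloxy)-2-[(3S)-8-(benzyloxy)-3-(tert-butyldimethylsilyloxy)-2,2-dimethylchroman-6-yl]-2,3,5,6-tetrahydro-4H-chromen-4-one F2. The two are diastereomers and would be separated by preparative chromatography on a cellulose carbamate chiral stationary phase. The unwanted epimer would be re-equilibrated with DBU in toluene (retro-oxa-Michael opening to the enone and reclosure) and separated again. The fallback comes back to the route at 22.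

2. Step 4. The lithium amide may remove a proton from the ring CH2 next to the benzyloxy-bearing carbon instead of the methyl group, the mono-silyl ether may be the acetyl-O-silylated isomer, and the bis(silyl) diene may hydrolyse on handling.
   Fallback: setting out from 5, the kinetic lithium enolate route is replaced by soft enolisation of the diketone itself with Me3SiOTf (2.2 equiv) and Et3N in Et2O at 0 °C. Both carbonyl oxygens are silylated in turn, and the silylated cation is expected to lose a proton from the methyl group whichever oxygen reacts first. The ether layer is decanted from the ammonium triflate and used at once. This makes no compound outside the list (F0) and comes back to the route at 8.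

3. Step 2. O-acylation of the enolate, consumption of the acyl donor by the amide base, or a second acylation may lower the conversion to the C-acylated diketone.
   Fallback: the acylation is replaced by an aldol addition and an oxidation. Setting out from 3 (through enolate 4 at −78 °C), addition to acetaldehyde would give 3-(benzyloxy)-6-(1-hydroxyethyl)cyclohex-2-en-1-one F3 as a diastereomer mixture of no consequence. Dess–Martin periodinane in CH2Cl2 would oxidise it to the β-diketone, coming back to the route at 5.

Further compounds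
F1 | step 12 | (3R)-1-[4-(benzyloxy)-2-hydroxycyclohexa-1,3-dien-1-yl]-3-[(3S)-8-(benzyloxy)-3-(tert-butyldimethylsilyloxy)-2,2-dimethylchroman-6-yl]-3-hydroxypropan-1-one | CC1(C)Oc2c(OCc3ccccc3)cc([C@H](O)CC(=O)C4=C(O)C=C(OCc5ccccc5)CC4)cc2C[C@@H]1O[Si](C)(C)C(C)(C)C
F2 | step 12 | (2R)-7-(benzyloxy)-2-[(3S)-8-(benzyloxy)-3-(tert-butyldimethylsilyloxy)-2,2-dimethylchroman-6-yl]-2,3,5,6-tetrahydro-4H-chromen-4-one | CC1(C)Oc2c(OCc3ccccc3)cc([C@H]4CC(=O)C5=C(O4)C=C(OCc6ccccc6)CC5)cc2C[C@@H]1O[Si](C)(C)C(C)(C)C
F0 | step 4 | none | none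
F3 | step 2 | 3-(benzyloxy)-6-(1-hydroxyethyl)cyclohex-2-en-1-one | CC(O)C1CCC(OCc2ccccc2)=CC1=O
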